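Beside the gamma flask stand its neighbours eta, alpha and theta, which keep the substrate charge and raise the partner charge from 0.120 M to 0.200 M, 0.400 M and 0.800 M, and I want to know what that does to the open intermediate after 1.0 min.

common to all: substrate 0.80 M; time 1.0 min

| flask | partner |
|---|---|
| gamma | 0.120 M |
| eta | 0.200 M |
| alpha | 0.400 M |
| theta | 0.800 M |

    partner → second intermediate (k1 = 0.0053 s⁻¹)
    open intermediate + second intermediate → target (k2 = 0.0058 M⁻¹ s⁻¹)
    substrate → open intermediate (k3 = 0.023 s⁻¹)
    2 second intermediate → homo product (k4 = 0.0021 M⁻¹ s⁻¹)

- for a step with 2 of a species take k times the square, and two of it per event
- "hardly changes" means that all values lie within two and a half points (for a concentration: within two and a half percent of the largest)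
- run time (gamma): 1.0 min

1. amount of open intermediate at the end, in percent of the substrate charged for gamma, eta, alpha, theta, in this order
2. the shape of the row from first to last (rises all the way / rises, then falls / hardly changes / falls all the way / falls, then rises)

The substrate opens by a first-order step with a half-life of 0.50 min, and the partner has no part in that step, so in each flask the share opened by the end is 74.8%, which is the ceiling for the row. The partner lowers the row in this way: it turns into second intermediate, with a half-life of 2.2 min, slower than the substrate opens, and the second intermediate then takes open intermediate away into target, one for each turn. So the row stands below the ceiling by the target formed. I neglect what the intermediates lose, so that each rises towards its own charge along its first-order curve, and the rate of target is the second constant times both charges times both rising fractions. Dividing by the substrate charge removes that charge, and what remains of the run is the overlap time, 4.93 s, the time for which both intermediates would have to stand at their full charges to give the same target. Target as a share of the substrate charged is then the second constant times the partner charge times the overlap time, which is 0.343% for gamma and 2.29% for theta. I therefore commit to 74.5%, 74.3%, 73.7% and 72.5%, a spread of 1.9 percentage points, which is less than the 2.5 points allowed, so I call the row flat.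

The forecast gives 74.5%, 74.3%, 73.7% and 72.7%, “so the row hardly changes”, and it parts from my figures in theta, where I have 72.5%. The simulation gives 74.5%, 74.3%, 73.8% and 72.7%, and the shape is: hardly changes.

With the overlap time of 4.93 s, gamma should hold 0.343% of target and holds 0.325%, while theta, at 2.29%, reads 2.12%, lower than reckoned. The early reading has the largest single effect on theta's open intermediate: with that early reading taken away and theta read at 10.0 min instead of 1.00 min, its open intermediate stands not at 72.7% but at 45.0%.

Its constants were set for the occasion; the result is computed.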